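C6 is the allylic carbinol carbon next to the C4=C5 E-olefin and lies gamma to the C12 carbonyl, so the C5–C6 bond is the one to cut: a C5 alkenylchromium adds to a C6 aldehyde to close the ten-membered carbocycle (ring A), and the C6 alkoxide then closes the gamma-lactone (ring B) on the C12 methyl ester.
Ring order: the C1/C10 oxirane (ring C) is made first, on the open chain, by Sharpless epoxidation of a Z allylic alcohol; rings A and B follow together in the key step.
The open chain is cut at C10=C1 (Still–Gennari olefination) into an iodo-enal (C1–C5 and C15, from pent-4-yn-1-ol) and a C10 phosphonate, whose C9–C10 bond comes from alkylation of the phosphonoacetate with a C9 triflate.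
C7 and C8 come from dimethyl (S)-malate by Fráter–Seebach allylation; the allyl group is the latent C11–C12 ester and the malate C4 carboxyl becomes the C6 aldehyde.
After the cyclisation: alpha-methylenation (C13), desilylation, acetate on O14, methacrylate on O8.
Key step: step 19

Remark: locants are germacrane locants (oxirane C1/C10, olefin C4=C5, lactone O–C6 and C12, ester oxygen on C8, C14 = CH2O on C10, C15 = methyl on C4); C12 is kept as an allyl group until the C14 ester has been reduced, because a hydride cannot tell the two esters apart.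

Step 1
Reactants: 1 pent-4-yn-1-ol
Product: 3 (4E)-5-iodo-4-methylpent-4-en-1-ol, via alkenylalane 2 (not isolated)
Conditions: Me3Al (3 equiv), Cp2ZrCl2 (0.25 equiv), CH2Cl2, 0 °C to rt; then I2, THF, −30 to 0 °C; aq. Na2S2O3 / potassium sodium tartrate work-up
Reagents that add atoms: trimethylaluminium C[Al](C)C; iodine II
Why: Zirconium-catalysed syn carboalumination of the terminal alkyne (Negishi carboalumination) places the methyl group on C4 and aluminium on C5, and iodinolysis of the C–Al bond with retention gives the E iodoalkene.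

Step 2
Reactants: 3 (4E)-5-iodo-4-methylpent-4-en-1-ol
Product: 4 (4E)-5-iodo-4-methylpent-4-enal
Conditions: Dess–Martin periodinane, NaHCO3, CH2Cl2, 0 °C to rt
Reagents that add atoms: none
Why: Dess–Martin oxidation turns the primary alcohol into the C1 aldehyde under buffered conditions that leave the iodoalkene alone.

Step 3
Reactants: 5 dimethyl (S)-malate
Product: 7 dimethyl (2S,3R)-2-hydroxy-3-(prop-2-en-1-yl)butanedioate, via dilithium alkoxide enolate 6 (not isolated)
Conditions: LiN(SiMe3)2 (2.2 equiv), THF, −78 °C; allyl bromide, −78 to −15 °C; NH4Cl quench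
Reagents that add atoms: allyl bromide C=CCBr
Why: In this Fráter–Seebach alkylation the chelated dilithium alkoxide enolate 6 is allylated on the face anti to the C8 alkoxide, which sets C7 (3R) relative to the malate-derived C8 centre.

Step 4
Reactants: 7 dimethyl (2S,3R)-2-hydroxy-3-(prop-2-en-1-yl)butanedioate
Product: 8 (2S,3S)-3-(prop-2-en-1-yl)butane-1,2,4-triol
Conditions: LiAlH4, THF, 0 °C to reflux; aqueous NaOH work-up
Reagents that add atoms: none
Why: LiAlH4 reduces both methyl esters to primary alcohols (ester reduction by hydride) without touching the terminal olefin or the two stereocenters.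

Step 5
Reactants: 8 (2S,3S)-3-(prop-2-en-1-yl)butane-1,2,4-triol
Product: 9 (2S)-2-[(4S)-2,2-dimethyl-1,3-dioxolan-4-yl]pent-4-en-1-ol
Conditions: 2,2-dimethoxypropane, TsOH·H2O (cat.), acetone, rt
Reagents that add atoms: 2,2-dimethoxypropane COC(C)(C)OC
Why: Acid-catalysed acetalisation under equilibrating conditions favours the five-membered dioxolane across the C8/C9 vicinal diol over the dioxane with its axial methyl group, which leaves only the C6 hydroxyl free.

Step 6
Reactants: 9 (2S)-2-[(4S)-2,2-dimethyl-1,3-dioxolan-4-yl]pent-4-en-1-ol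
Product: 10 (4S)-4-{(2S)-1-[(4-methoxyphenyl)methoxy]pent-4-en-2-yl}-2,2-dimethyl-1,3-dioxolane
Conditions: NaH, 4-methoxybenzyl chloride, Bu4NI (cat.), THF/DMF, 0 °C to rt
Reagents that add atoms: 4-methoxybenzyl chloride COc1ccc(CCl)cc1
Why: Williamson etherification of the sodium alkoxide with the benzylic chloride protects the C6 hydroxyl as a p-methoxybenzyl ether that can later be removed oxidatively.

Step 7
Reactants: 10 (4S)-4-{(2S)-1-[(4-methoxyphenyl)methoxy]pent-4-en-2-yl}-2,2-dimethyl-1,3-dioxolane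
Product: 11 (2S,3S)-3-{[(4-methoxyphenyl)methoxy]methyl}hex-5-ene-1,2-diol
Conditions: AcOH/H2O (4:1), 40 °C
Reagents that add atoms: none
Why: Aqueous acetic acid hydrolyses the dioxolane (acetal hydrolysis) while the benzylic ether is stable, which frees the C8/C9 diol.

Step 8
Reactants: 11 (2S,3S)-3-{[(4-methoxyphenyl)methoxy]methyl}hex-5-ene-1,2-diol
Product: 13 (2S,3S)-2-[(tert-butyldimethylsilyl)oxy]-3-{[(4-methoxyphenyl)methoxy]methyl}hex-5-en-1-yl trifluoromethanesulfonate, via hydroxy triflate 12 (not isolated)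
Conditions: Tf2O (1.05 equiv), 2,6-lutidine (3 equiv), CH2Cl2, −78 °C; then TBSOTf (1.2 equiv), −78 to −30 °C; cold work-up, used at once
Reagents that add atoms: trifluoromethanesulfonic anhydride O=S(=O)(OS(=O)(=O)C(F)(F)F)C(F)(F)F; tert-butyldimethylsilyl trifluoromethanesulfonate CC(C)(C)[Si](C)(C)OS(=O)(=O)C(F)(F)F
Why: At −78 °C triflic anhydride sulfonylates only the primary C9 hydroxyl and the silyl triflate then caps the C8 hydroxyl in the same flask (one-pot triflation–silylation of a terminal 1,2-diol), both without touching a stereocenter.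

Step 9
Reactants: 13 (2S,3S)-2-[(tert-butyldimethylsilyl)oxy]-3-{[(4-methoxyphenyl)methoxy]methyl}hex-5-en-1-yl trifluoromethanesulfonate; 14 methyl bis(2,2,2-trifluoroethyl)phosphonoacetate
Product: 16 methyl (4R,5S)-2-[bis(2,2,2-trifluoroethoxy)phosphoryl]-4-[(tert-butyldimethylsilyl)oxy]-5-{[(4-methoxyphenyl)methoxy]methyl}oct-7-enoate (both C2 epimers), via sodium phosphonate carbanion 15 (not isolated)
Conditions: 14 (2.0 equiv), NaH (1.9 equiv), THF, 0 °C; then 13, THF/DMF, −20 to 0 °C
Reagents that add atoms: none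
Why: The soft phosphonate-stabilised carbanion 15 displaces the primary triflate in an SN2 C-alkylation of the malonate type, run cold and with excess nucleophile so that substitution outruns dialkylation and attack of the C6 ether oxygen on C9, and the new C10 centre forms as an epimer mixture that the next step erases.

Step 10
Reactants: 16 methyl (4R,5S)-2-[bis(2,2,2-trifluoroethoxy)phosphoryl]-4-[(tert-butyldimethylsilyl)oxy]-5-{[(4-methoxyphenyl)methoxy]methyl}oct-7-enoate; 4 (4E)-5-iodo-4-methylpent-4-enal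
Product: 18 methyl (2Z,6E)-2-[(2R,3S)-2-[(tert-butyldimethylsilyl)oxy]-3-{[(4-methoxyphenyl)methoxy]methyl}hex-5-en-1-yl]-7-iodo-6-methylhepta-2,6-dienoate, via potassium phosphonate carbanion 17 (not isolated)
Conditions: KN(SiMe3)2 (1.05 equiv), 18-crown-6 (4 equiv), THF, −78 °C; then 4, −78 °C
Reagents that add atoms: none
Why: In the Still–Gennari olefination the trifluoroethyl phosphonate carbanion 17 adds to aldehyde 4 under dissociating conditions and the kinetic adduct collapses fast, so that the ester carbon C14 ends cis to the C2 chain in the trisubstituted C10=C1 olefin.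

Step 11
Reactants: 18 methyl (2Z,6E)-2-[(2R,3S)-2-[(tert-butyldimethylsilyl)oxy]-3-{[(4-methoxyphenyl)methoxy]methyl}hex-5-en-1-yl]-7-iodo-6-methylhepta-2,6-dienoate
Product: 19 (2Z,6E)-2-[(2R,3S)-2-[(tert-butyldimethylsilyl)oxy]-3-{[(4-methoxyphenyl)methoxy]methyl}hex-5-en-1-yl]-7-iodo-6-methylhepta-2,6-dien-1-ol
Conditions: iBu2AlH (2.5 equiv), CH2Cl2, −78 °C; aq. potassium sodium tartrate work-up
Reagents that add atoms: none
Why: iBu2AlH reduces the conjugated methyl ester 1,2 to the allylic alcohol at low temperature (ester reduction by an aluminium hydride) without isomerising the Z olefin or touching the iodoalkene.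

Step 12
Reactants: 19 (2Z,6E)-2-[(2R,3S)-2-[(tert-butyldimethylsilyl)oxy]-3-{[(4-methoxyphenyl)methoxy]methyl}hex-5-en-1-yl]-7-iodo-6-methylhepta-2,6-dien-1-ol
Product: 20 {(2S,3R)-2-[(2R,3S)-2-[(tert-butyldimethylsilyl)oxy]-3-{[(4-methoxyphenyl)methoxy]methyl}hex-5-en-1-yl]-3-[(3E)-4-iodo-3-methylbut-3-en-1-yl]oxiran-2-yl}methanol
Conditions: Ti(OiPr)4 (0.5 equiv), L-(+)-diethyl tartrate (0.6 equiv), t-BuOOH (2 equiv, decane), 4 Å molecular sieves, CH2Cl2, −20 °C
Reagents that add atoms: tert-butyl hydroperoxide CC(C)(C)OO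
Why: In the Sharpless asymmetric epoxidation the allylic hydroxyl binds the titanium tartrate complex, and with L-(+)-tartrate the oxygen is delivered to the lower face when the CH2OH group is drawn at the lower right of the olefin plane, which gives the 10S,1R oxirane under reagent control while the terminal olefin and the iodoalkene, lacking an allylic hydroxyl, do not react.

Step 13
Reactants: 20 {(2S,3R)-2-[(2R,3S)-2-[(tert-butyldimethylsilyl)oxy]-3-{[(4-methoxyphenyl)methoxy]methyl}hex-5-en-1-yl]-3-[(3E)-4-iodo-3-methylbut-3-en-1-yl]oxiran-2-yl}methanol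
Product: 21 tert-butyldimethylsilyl ether of 20 at O14
Conditions: TBSCl, imidazole, DMF, 0 °C to rt
Reagents that add atoms: tert-butyldimethylsilyl chloride CC(C)(C)[Si](C)(C)Cl
Why: Silylation of the primary hydroxyl with the silyl chloride and imidazole (silyl ether formation) protects C14 under conditions that do not open the oxirane.

Step 14
Reactants: 21 tert-butyldimethylsilyl ether of 20 at O14
Product: 23 (3S,4R)-4-[(tert-butyldimethylsilyl)oxy]-5-[(2S,3R)-2-{[(tert-butyldimethylsilyl)oxy]methyl}-3-[(3E)-4-iodo-3-methylbut-3-en-1-yl]oxiran-2-yl]-3-{[(4-methoxyphenyl)methoxy]methyl}pentanal, via vicinal diol 22 (not isolated)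
Conditions: OsO4 (2 mol %), N-methylmorpholine N-oxide, acetone/H2O, rt; then NaIO4, THF/pH 7 buffer, 0 °C
Reagents that add atoms: osmium tetroxide O=[Os](=O)(=O)=O (oxygen donor, regenerated by the N-oxide); N-methylmorpholine N-oxide C[N+]1([O-])CCOCC1
Why: OsO4-catalysed dihydroxylation followed by periodate cleavage (Lemieux–Johnson type sequence) acts on the monosubstituted terminal olefin much faster than on the trisubstituted, electron-poor iodoalkene, and unmasks C12 as the aldehyde with loss of one carbon.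

Step 15
Reactants: 23 the C12 aldehyde
Product: 24 (3S,4R)-4-[(tert-butyldimethylsilyl)oxy]-5-[(2S,3R)-2-{[(tert-butyldimethylsilyl)oxy]methyl}-3-[(3E)-4-iodo-3-methylbut-3-en-1-yl]oxiran-2-yl]-3-{[(4-methoxyphenyl)methoxy]methyl}pentanoic acid
Conditions: NaClO2, NaH2PO4, 2-methyl-2-butene, t-BuOH/H2O, 0 °C to rt
Reagents that add atoms: sodium chlorite [Na+].[O-]Cl=O
Why: Pinnick oxidation converts the aldehyde into the acid at buffered pH with 2-methyl-2-butene as hypochlorite scavenger, conditions tolerated by the oxirane, the silyl ethers, the benzylic ether and the iodoalkene.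

Step 16
Reactants: 24 the C12 carboxylic acid
Product: 25 methyl (3S,4R)-4-[(tert-butyldimethylsilyl)oxy]-5-[(2S,3R)-2-{[(tert-butyldimethylsilyl)oxy]methyl}-3-[(3E)-4-iodo-3-methylbut-3-en-1-yl]oxiran-2-yl]-3-{[(4-methoxyphenyl)methoxy]methyl}pentanoate
Conditions: Me3SiCHN2, PhMe/MeOH, 0 °C
Reagents that add atoms: trimethylsilyldiazomethane C[Si](C)(C)C=[N+]=[N-]
Why: Methylation of the carboxylic acid with Me3SiCHN2 in the presence of methanol (diazoalkane esterification) gives the C12 methyl ester under neutral conditions.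

Step 17
Reactants: 25 the C12 methyl ester
Product: 26 methyl (3S,4R)-4-[(tert-butyldimethylsilyl)oxy]-5-[(2S,3R)-2-{[(tert-butyldimethylsilyl)oxy]methyl}-3-[(3E)-4-iodo-3-methylbut-3-en-1-yl]oxiran-2-yl]-3-(hydroxymethyl)pentanoate
Conditions: DDQ (1.3 equiv), CH2Cl2/pH 7 buffer (10:1), 0 °C; used directly
Reagents that add atoms: none
Why: DDQ removes the p-methoxybenzyl ether by oxidative cleavage in buffered medium, and the gamma-hydroxy ester is carried forward at once so that it does not lactonise.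

Step 18
Reactants: 26 the C6 primary alcohol
Product: 27 methyl (3R,4R)-4-[(tert-butyldimethylsilyl)oxy]-5-[(2S,3R)-2-{[(tert-butyldimethylsilyl)oxy]methyl}-3-[(3E)-4-iodo-3-methylbut-3-en-1-yl]oxiran-2-yl]-3-formylpentanoate
Conditions: Dess–Martin periodinane, NaHCO3, CH2Cl2, 0 °C; used at once
Reagents that add atoms: none
Why: Buffered Dess–Martin oxidation gives the C6 aldehyde without base, so that the C7 centre alpha to the aldehyde and beta to the silyloxy group is neither epimerised nor eliminated.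

Step 19
Reactants: 27 the epoxy alkenyl iodide aldehyde ester
Product: 30 (1R,6R,7S,8R,10S)-8,14-bis[(tert-butyldimethylsilyl)oxy]-1,10-epoxygermacr-4E-en-12,6-olide, via alkenylchromium 28 (not isolated), via chromium alkoxide 29 (not isolated)
Conditions: CrCl2 (12 equiv), NiCl2 (0.2 equiv), degassed DMSO, rt, 27 added over 12 h (final 2 mM); aq. sodium serinate work-up; crude stirred with silica gel in CH2Cl2, rt
Reagents that add atoms: none
Why: Divalent chromium reduces NiCl2 to zerovalent nickel, which inserts into the C5–I bond with retention of the E geometry, and transmetalation gives the trivalent alkenylchromium 28 that adds 1,2 to the C6 aldehyde, the closest known reaction type being the intramolecular Nozaki–Hiyama–Kishi alkenyl iodide–aldehyde macrocyclisation. Ring A (the ten-membered carbocycle) closes by 10-exo-trig attack of C5 on the C6 carbonyl, helped by the E olefin and the trans oxirane, which take rotors out of the chain, and by slow addition at high dilution. Ring B (the gamma-lactone) closes by 5-exo-trig acyl substitution of the C6 chromium alkoxide 29 on the C12 methyl ester with loss of methoxide, in the flask or at the latest on the silica treatment. The new C6 stereocenter is controlled by C7: in the Felkin–Anh arrangement the C8 branch stands anti to the incoming C5 and the CH2CO2Me arm flanks the carbonyl oxygen, which leads to the 6R alcohol and hence to the trans-fused lactone. The step needs chemoselectivity for the aldehyde over the ester, the oxirane and the silyl ethers, which the mild, non-basic organochromium reagent secures, and it needs the 6,7-trans face selectivity, which rests on this 1,2-induction within the conformationally restricted ring-forming transition state.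

Step 20
Reactants: 30 the bis-silyl epoxy lactone
Product: 32 13-(dimethylamino)-11,13-dihydro derivative of 30 (alpha-dimethylaminomethyl lactone; C11 epimers), via lithium enolate 31 (not isolated)
Conditions: LiN(SiMe3)2 (1.3 equiv), THF, −78 °C; Me2N=CH2 I (Eschenmoser's salt, 3 equiv), −78 to 0 °C
Reagents that add atoms: N,N-dimethylmethylideneammonium iodide C=[N+](C)C.[I-]
Why: Deprotonation of the lactone at C11 and aminomethylation of the lithium enolate 31 with the preformed iminium salt (Mannich reaction) introduces C13, the C11 configuration being of no consequence.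

Step 21
Reactants: 32 the alpha-dimethylaminomethyl lactone
Product: 34 (1R,6R,7S,8R,10S)-8,14-bis[(tert-butyldimethylsilyl)oxy]-1,10-epoxygermacra-4E,11(13)-dien-12,6-olide, via trimethylammonium iodide 33 (not isolated)
Conditions: MeI, MeOH/CH2Cl2, rt; then NaHCO3, CH2Cl2/H2O, rt
Reagents that add atoms: none
Why: Quaternisation of the amine with MeI and mild base-induced beta-elimination of trimethylamine (Hofmann-type elimination) gives the exocyclic C11=C13 methylene and removes the C11 stereocenter.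

Step 22
Reactants: 34 the bis-silyl alpha-methylene lactone
Product: 35 (1R,6R,7R,8R,10S)-8,14-dihydroxy-1,10-epoxygermacra-4E,11(13)-dien-12,6-olide
Conditions: HF·pyridine, pyridine, THF, 0 °C to rt
Reagents that add atoms: none
Why: Buffered HF·pyridine cleaves both silyl ethers (fluoride-mediated desilylation) without the basic conditions that could trigger translactonisation to O8 or conjugate addition to the methylene lactone.

Step 23
Reactants: 35 the 8,14-diol
Product: 36 (1R,6R,7R,8R,10S)-14-acetoxy-8-hydroxy-1,10-epoxygermacra-4E,11(13)-dien-12,6-olide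
Conditions: AcCl (1.1 equiv), 2,4,6-collidine, CH2Cl2, −78 °C
Reagents that add atoms: acetyl chloride CC(Cl)=O
Why: At −78 °C acetyl chloride with the hindered base collidine acylates the primary C14 hydroxyl much faster than the secondary C8 hydroxyl (kinetically selective acylation).

Step 24
Reactants: 36 the 14-acetate with free C8 hydroxyl
Product: 37 (1R,6R,7R,8R,10S)-14-acetoxy-1,10-epoxy-8-(2-methylprop-2-enoyloxy)germacra-4E,11(13)-dien-12,6-olide (CNP0150481.3)
Conditions: methacrylic anhydride, Et3N, DMAP (cat.), CH2Cl2, 0 °C to rt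
Reagents that add atoms: methacrylic anhydride C=C(C)C(=O)OC(=O)C(C)=C
Why: DMAP-catalysed acylation of the remaining secondary C8 hydroxyl with methacrylic anhydride (nucleophilic acyl-transfer catalysis) installs the methacrylate with retention at C8 and completes the target.

Compound list
1 | pent-4-yn-1-ol | C#CCCCO | starting material
2 | dimethyl[(1E)-5-(dimethylalumanyloxy)-2-methylpent-1-en-1-yl]alane | C[Al](C)OCCC/C(C)=C/[Al](C)C | intermediate
3 | (4E)-5-iodo-4-methylpent-4-en-1-ol | OCCC/C(C)=C/I | intermediate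
4 | (4E)-5-iodo-4-methylpent-4-enal | O=CCC/C(C)=C/I | intermediate
5 | dimethyl (S)-malate | COC(=O)C[C@H](O)C(=O)OC | starting material
6 | dilithium alkoxide enolate of 5 (both oxygens cis on the enolate bond) | COC(=O)[C@@H](O[Li])/C=C(\O[Li])OC | intermediate
7 | dimethyl (2S,3R)-2-hydroxy-3-(prop-2-en-1-yl)butanedioate | COC(=O)[C@H](CC=C)[C@H](O)C(=O)OC | intermediate
8 | (2S,3S)-3-(prop-2-en-1-yl)butane-1,2,4-triol | OC[C@H](CC=C)[C@H](O)CO | intermediate
9 | (2S)-2-[(4S)-2,2-dimethyl-1,3-dioxolan-4-yl]pent-4-en-1-ol | OC[C@H](CC=C)[C@H]1COC(C)(C)O1 | intermediate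
10 | (4S)-4-{(2S)-1-[(4-methoxyphenyl)methoxy]pent-4-en-2-yl}-2,2-dimethyl-1,3-dioxolane | COc1ccc(COC[C@H](CC=C)[C@H]2COC(C)(C)O2)cc1 | intermediate
11 | (2S,3S)-3-{[(4-methoxyphenyl)methoxy]methyl}hex-5-ene-1,2-diol | COc1ccc(COC[C@H](CC=C)[C@H](O)CO)cc1 | intermediate
12 | (2S,3S)-2-hydroxy-3-{[(4-methoxyphenyl)methoxy]methyl}hex-5-en-1-yl trifluoromethanesulfonate | COc1ccc(COC[C@H](CC=C)[C@H](O)COS(=O)(=O)C(F)(F)F)cc1 | intermediate
13 | (2S,3S)-2-[(tert-butyldimethylsilyl)oxy]-3-{[(4-methoxyphenyl)methoxy]methyl}hex-5-en-1-yl trifluoromethanesulfonate | COc1ccc(COC[C@H](CC=C)[C@H](O[Si](C)(C)C(C)(C)C)COS(=O)(=O)C(F)(F)F)cc1 | intermediate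
14 | methyl bis(2,2,2-trifluoroethyl)phosphonoacetate | COC(=O)CP(=O)(OCC(F)(F)F)OCC(F)(F)F | starting material
15 | sodium carbanion of 14 | [Na+].COC(=O)[CH-]P(=O)(OCC(F)(F)F)OCC(F)(F)F | intermediate
16 | methyl (4R,5S)-2-[bis(2,2,2-trifluoroethoxy)phosphoryl]-4-[(tert-butyldimethylsilyl)oxy]-5-{[(4-methoxyphenyl)methoxy]methyl}oct-7-enoate (both C2 epimers) | COc1ccc(COC[C@H](CC=C)[C@H](O[Si](C)(C)C(C)(C)C)CC(C(=O)OC)P(=O)(OCC(F)(F)F)OCC(F)(F)F)cc1 | intermediate
17 | potassium carbanion of 16 | [K+].COc1ccc(COC[C@H](CC=C)[C@H](O[Si](C)(C)C(C)(C)C)C[C-](C(=O)OC)P(=O)(OCC(F)(F)F)OCC(F)(F)F)cc1 | intermediate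
18 | methyl (2Z,6E)-2-[(2R,3S)-2-[(tert-butyldimethylsilyl)oxy]-3-{[(4-methoxyphenyl)methoxy]methyl}hex-5-en-1-yl]-7-iodo-6-methylhepta-2,6-dienoate | COc1ccc(COC[C@H](CC=C)[C@H](O[Si](C)(C)C(C)(C)C)C/C(C(=O)OC)=C/CC/C(C)=C/I)cc1 | intermediate
19 | (2Z,6E)-2-[(2R,3S)-2-[(tert-butyldimethylsilyl)oxy]-3-{[(4-methoxyphenyl)methoxy]methyl}hex-5-en-1-yl]-7-iodo-6-methylhepta-2,6-dien-1-ol | COc1ccc(COC[C@H](CC=C)[C@H](O[Si](C)(C)C(C)(C)C)C/C(CO)=C/CC/C(C)=C/I)cc1 | intermediate
20 | {(2S,3R)-2-[(2R,3S)-2-[(tert-butyldimethylsilyl)oxy]-3-{[(4-methoxyphenyl)methoxy]methyl}hex-5-en-1-yl]-3-[(3E)-4-iodo-3-methylbut-3-en-1-yl]oxiran-2-yl}methanol | COc1ccc(COC[C@H](CC=C)[C@H](O[Si](C)(C)C(C)(C)C)C[C@@]2(CO)O[C@@H]2CC/C(C)=C/I)cc1 | intermediate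
21 | tert-butyldimethylsilyl ether of 20 at O14 | COc1ccc(COC[C@H](CC=C)[C@H](O[Si](C)(C)C(C)(C)C)C[C@@]2(CO[Si](C)(C)C(C)(C)C)O[C@@H]2CC/C(C)=C/I)cc1 | intermediate
22 | vicinal diol from the terminal olefin of 21 (carbinol epimers) | COc1ccc(COC[C@H](CC(O)CO)[C@H](O[Si](C)(C)C(C)(C)C)C[C@@]2(CO[Si](C)(C)C(C)(C)C)O[C@@H]2CC/C(C)=C/I)cc1 | intermediate
23 | (3S,4R)-4-[(tert-butyldimethylsilyl)oxy]-5-[(2S,3R)-2-{[(tert-butyldimethylsilyl)oxy]methyl}-3-[(3E)-4-iodo-3-methylbut-3-en-1-yl]oxiran-2-yl]-3-{[(4-methoxyphenyl)methoxy]methyl}pentanal | COc1ccc(COC[C@H](CC=O)[C@H](O[Si](C)(C)C(C)(C)C)C[C@@]2(CO[Si](C)(C)C(C)(C)C)O[C@@H]2CC/C(C)=C/I)cc1 | intermediate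
24 | the corresponding (3S,4R)-pentanoic acid | COc1ccc(COC[C@H](CC(=O)O)[C@H](O[Si](C)(C)C(C)(C)C)C[C@@]2(CO[Si](C)(C)C(C)(C)C)O[C@@H]2CC/C(C)=C/I)cc1 | intermediate
25 | the corresponding methyl (3S,4R)-pentanoate | COc1ccc(COC[C@H](CC(=O)OC)[C@H](O[Si](C)(C)C(C)(C)C)C[C@@]2(CO[Si](C)(C)C(C)(C)C)O[C@@H]2CC/C(C)=C/I)cc1 | intermediate
26 | methyl (3S,4R)-4-[(tert-butyldimethylsilyl)oxy]-5-[(2S,3R)-2-{[(tert-butyldimethylsilyl)oxy]methyl}-3-[(3E)-4-iodo-3-methylbut-3-en-1-yl]oxiran-2-yl]-3-(hydroxymethyl)pentanoate | OC[C@H](CC(=O)OC)[C@H](O[Si](C)(C)C(C)(C)C)C[C@@]1(CO[Si](C)(C)C(C)(C)C)O[C@@H]1CC/C(C)=C/I | intermediate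
27 | methyl (3R,4R)-4-[(tert-butyldimethylsilyl)oxy]-5-[(2S,3R)-2-{[(tert-butyldimethylsilyl)oxy]methyl}-3-[(3E)-4-iodo-3-methylbut-3-en-1-yl]oxiran-2-yl]-3-formylpentanoate | O=C[C@H](CC(=O)OC)[C@H](O[Si](C)(C)C(C)(C)C)C[C@@]1(CO[Si](C)(C)C(C)(C)C)O[C@@H]1CC/C(C)=C/I | intermediate
28 | alkenylchromium dichloride from 27 (chromium in place of iodine on C5) | O=C[C@H](CC(=O)OC)[C@H](O[Si](C)(C)C(C)(C)C)C[C@@]1(CO[Si](C)(C)C(C)(C)C)O[C@@H]1CC/C(C)=C/[Cr](Cl)Cl | intermediate
29 | ten-membered C6 chromium alkoxide with the C12 methyl ester still open | CC(C)(C)[Si](C)(C)O[C@@H]1C[C@@]2(CO[Si](C)(C)C(C)(C)C)O[C@@H]2CC/C(C)=C/[C@@H](O[Cr](Cl)Cl)[C@@H]1CC(=O)OC | intermediate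
30 | (1R,6R,7S,8R,10S)-8,14-bis[(tert-butyldimethylsilyl)oxy]-1,10-epoxygermacr-4E-en-12,6-olide | CC(C)(C)[Si](C)(C)O[C@@H]1C[C@@]2(CO[Si](C)(C)C(C)(C)C)O[C@@H]2CC/C(C)=C/[C@H]2OC(=O)C[C@@H]21 | intermediate
31 | lithium enolate of 30 | CC(C)(C)[Si](C)(C)O[C@@H]1C[C@@]2(CO[Si](C)(C)C(C)(C)C)O[C@@H]2CC/C(C)=C/[C@H]2OC(O[Li])=C[C@@H]21 | intermediate
32 | 13-(dimethylamino)-11,13-dihydro derivative of 30 (C11 epimers) | CC(C)(C)[Si](C)(C)O[C@@H]1C[C@@]2(CO[Si](C)(C)C(C)(C)C)O[C@@H]2CC/C(C)=C/[C@H]2OC(=O)C(CN(C)C)[C@@H]21 | intermediate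
33 | trimethylammonium iodide of 32 | CC(C)(C)[Si](C)(C)O[C@@H]1C[C@@]2(CO[Si](C)(C)C(C)(C)C)O[C@@H]2CC/C(C)=C/[C@H]2OC(=O)C(C[N+](C)(C)C)[C@@H]21.[I-] | intermediate
34 | (1R,6R,7S,8R,10S)-8,14-bis[(tert-butyldimethylsilyl)oxy]-1,10-epoxygermacra-4E,11(13)-dien-12,6-olide | CC(C)(C)[Si](C)(C)O[C@@H]1C[C@@]2(CO[Si](C)(C)C(C)(C)C)O[C@@H]2CC/C(C)=C/[C@H]2OC(=O)C(=C)[C@@H]21 | intermediate
35 | (1R,6R,7R,8R,10S)-8,14-dihydroxy-1,10-epoxygermacra-4E,11(13)-dien-12,6-olide | O[C@@H]1C[C@@]2(CO)O[C@@H]2CC/C(C)=C/[C@H]2OC(=O)C(=C)[C@@H]21 | intermediate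
36 | (1R,6R,7R,8R,10S)-14-acetoxy-8-hydroxy-1,10-epoxygermacra-4E,11(13)-dien-12,6-olide | O[C@@H]1C[C@@]2(COC(C)=O)O[C@@H]2CC/C(C)=C/[C@H]2OC(=O)C(=C)[C@@H]21 | intermediate
37 | (1R,6R,7R,8R,10S)-14-acetoxy-1,10-epoxy-8-(2-methylprop-2-enoyloxy)germacra-4E,11(13)-dien-12,6-olide (CNP0150481.3) | C=C(C)C(=O)O[C@@H]1C[C@@]2(COC(C)=O)O[C@@H]2CC/C(C)=C/[C@H]2OC(=O)C(=C)[C@@H]21 | target

Total step count: 24. Longest linear sequence: 22 steps (steps 3 to 24, from dimethyl (S)-malate); steps 1 and 2 form the side branch that joins in step 10.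

Steps most likely to fail

Step 19 (key step). The addition may show poor facial selectivity at C6, so that the cis-fused 6-epimer forms beside 30; intermolecular coupling and protodeiodination of the alkenylchromium may also compete with ring closure. The fallback sets out from 27 and comes back at 30. The cyclisation is run as described and the cis-fused 6-epi lactone F1 is separated. F1 is saponified (LiOH, THF/H2O, 0 °C) to the hydroxy acid F2, which after cold acidification is closed at once by Mitsunobu lactonisation (PPh3, diisopropyl azodicarboxylate, toluene, high dilution). The carboxylate displaces the activated C6 oxygen with inversion and gives 30. C6 is then set by an invertive C–O bond formation and no longer by face selection in the C–C bond formation.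

Step 9. The C-alkylation of the hindered, weakly nucleophilic carbanion may be slow, and the triflate may meanwhile be lost by attack of the C6 ether oxygen on C9 (cyclic ether formation with loss of the benzylic group); double alkylation is a further drain. The fallback sets out from 11 and comes back at 16, and it makes the C9–C10 bond by condensation, not by substitution. Diol 11 is silylated twice (TBSOTf, 2,6-lutidine) to the bis-silyl ether F3. The primary silyl ether is cleaved selectively (HF·pyridine, pyridine, THF, 0 °C) to the primary alcohol F4, and Dess–Martin oxidation gives the alpha-silyloxy aldehyde F5. Knoevenagel condensation of F5 with 14 (TiCl4, N-methylmorpholine, THF, 0 °C) gives the alkylidene phosphonoacetate F6, and conjugate reduction (NaBH4, THF/EtOH, −20 °C) gives 16.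

Step 23. Discrimination between the two free hydroxyls may be lost (diacetate formation or acetyl migration), the C14 hydroxyl being primary but attached to the fully substituted oxirane carbon. The fallback sets out from 34 and comes back at 36, and it unveils the two oxygens one after the other. The primary silyl ether of 34 is cleaved first (HF·pyridine, pyridine, THF, 0 °C, stopped early) to the 14-alcohol F7. F7 is acetylated (Ac2O, pyridine, DMAP) to the 14-acetate 8-silyl ether F8, and the secondary silyl ether is then removed (HF·pyridine, THF, rt) to give 36.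

Further compounds
F1 | step 19 | (1R,6S,7S,8R,10S)-8,14-bis[(tert-butyldimethylsilyl)oxy]-1,10-epoxygermacr-4E-en-12,6-olide (cis-fused 6-epimer of 30) | CC(C)(C)[Si](C)(C)O[C@@H]1C[C@@]2(CO[Si](C)(C)C(C)(C)C)O[C@@H]2CC/C(C)=C/[C@@H]2OC(=O)C[C@@H]21
F2 | step 19 | ten-membered 6S hydroxy acid from opening the lactone of F1 (C6 hydroxyl, C12 carboxylic acid) | CC(C)(C)[Si](C)(C)O[C@@H]1C[C@@]2(CO[Si](C)(C)C(C)(C)C)O[C@@H]2CC/C(C)=C/[C@H](O)[C@@H]1CC(=O)O
F3 | step 9 | (2S,3S)-1,2-bis[(tert-butyldimethylsilyl)oxy]-3-{[(4-methoxyphenyl)methoxy]methyl}hex-5-ene | COc1ccc(COC[C@H](CC=C)[C@H](O[Si](C)(C)C(C)(C)C)CO[Si](C)(C)C(C)(C)C)cc1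
F4 | step 9 | (2S,3S)-2-[(tert-butyldimethylsilyl)oxy]-3-{[(4-methoxyphenyl)methoxy]methyl}hex-5-en-1-ol | COc1ccc(COC[C@H](CC=C)[C@H](O[Si](C)(C)C(C)(C)C)CO)cc1
F5 | step 9 | (2S,3S)-2-[(tert-butyldimethylsilyl)oxy]-3-{[(4-methoxyphenyl)methoxy]methyl}hex-5-enal | COc1ccc(COC[C@H](CC=C)[C@H](O[Si](C)(C)C(C)(C)C)C=O)cc1
F6 | step 9 | methyl (4S,5S)-2-[bis(2,2,2-trifluoroethoxy)phosphoryl]-4-[(tert-butyldimethylsilyl)oxy]-5-{[(4-methoxyphenyl)methoxy]methyl}octa-2,7-dienoate (olefin isomers) | COc1ccc(COC[C@H](CC=C)[C@H](O[Si](C)(C)C(C)(C)C)C=C(C(=O)OC)P(=O)(OCC(F)(F)F)OCC(F)(F)F)cc1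
F7 | step 23 | (1R,6R,7S,8R,10S)-8-[(tert-butyldimethylsilyl)oxy]-14-hydroxy-1,10-epoxygermacra-4E,11(13)-dien-12,6-olide | CC(C)(C)[Si](C)(C)O[C@@H]1C[C@@]2(CO)O[C@@H]2CC/C(C)=C/[C@H]2OC(=O)C(=C)[C@@H]21
F8 | step 23 | (1R,6R,7S,8R,10S)-14-acetoxy-8-[(tert-butyldimethylsilyl)oxy]-1,10-epoxygermacra-4E,11(13)-dien-12,6-olide | CC(C)(C)[Si](C)(C)O[C@@H]1C[C@@]2(COC(C)=O)O[C@@H]2CC/C(C)=C/[C@H]2OC(=O)C(=C)[C@@H]21
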